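**Retrosynthetic overview**

1. The tertiary hydroperoxide and the E-enone come last, by a Schenck ene reaction on a prenyl ketone; the ring oxirane comes from a hydroxyl-directed epoxidation of the ring allylic alcohol, cis to the side chain.
2. The 6-acyloxy-2-methylcyclohex-2-enone with its formyl-oxirane side chain comes from a retro-aldol C–C cleavage of a bicyclo[2.2.2]octenone, which releases the side chain from a bridge.
3. The bicycle comes from a one-pot Adler–Becker dearomatisation of 2-(hydroxymethyl)-6-methylphenol and Diels–Alder reaction with a cis-enediol silyl ether/ester. This forms the bond from the ring C=O carbon to the methyl-bearing ring carbon and the bond from the acyloxy-bearing ring carbon to the ring carbon that carries the side chain.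
4. Enabling feature: the ring carbons C(CH3)–CH(epoxide)–CH2–CH, the quaternary oxirane carbon and the side-chain C=O carbon are the six carbons of a benzene ring whose CH2OH and OH become the oxirane CH2–O and that C=O (a spiro-epoxy cyclohexa-2,4-dienone). The ring C=O and CH–O-acyl carbons are a cis-1,2-dioxygenated alkene.
5. Ring order: arene (bought) → side-chain oxirane (spiro) → bicyclo[2.2.2]octene → cyclohexenone by bridge cleavage → ring oxirane. Absolute configuration comes from kinetic resolution of the first chiral intermediate.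

Key step: step 3

Remark: the side-chain carbinol carbon made in steps 5 and 10 is later cleaved from the ring or oxidised, so its configuration is left open (no descriptor in the SMILES); compounds 1 and 4 are taken as commercial.

**Route**

Step 1
Reactants: 1 allyl 3-methylbutanoate
Product: 2 2-oxoethyl 3-methylbutanoate
Conditions: O3, CH2Cl2, −78 °C; then Me2S
Reagents that add atoms: ozone, O=[O+][O-]
Why: Ozonolysis of the terminal alkene with reductive work-up should give the α-acyloxy aldehyde, the ester being inert.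

Step 2
Reactants: 2 2-oxoethyl 3-methylbutanoate
Product: 3 (Z)-2-[(triethylsilyl)oxy]ethenyl 3-methylbutanoate
Conditions: Et3SiOTf, Et3N, CH2Cl2, −78 to 0 °C
Reagents that add atoms: triethylsilyl trifluoromethanesulfonate, CC[Si](CC)(CC)OS(=O)(=O)C(F)(F)F
Why: Soft enolisation and O-silylation (silyl enol ether formation) of an α-oxygenated aldehyde, a substrate class that gives the (Z)-enol silane.

Step 3
Reactants: 4 2-(hydroxymethyl)-6-methylphenol; 3 (Z)-2-[(triethylsilyl)oxy]ethenyl 3-methylbutanoate
Product: 6 racemic 4-methyl-3-oxo-8-[(triethylsilyl)oxy]spiro[bicyclo[2.2.2]oct-5-ene-2,2′-oxiran]-7-yl 3-methylbutanoate (both oxygens at C7 and C8 syn to the C5=C6 bridge; oxirane oxygen syn to the C7–C8 bridge), via spiroepoxy dienone 5 (not isolated)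
Conditions: NaIO4, MeCN–H2O, 0 °C; CH2Cl2 extraction at 0 °C, then 3 (3 equiv), 0 °C to rt
Reagents that add atoms: none
Why: Periodate converts the salicyl alcohol through its aryl periodate ester into the spiro-epoxy cyclohexa-2,4-dienone 5 (Adler–Becker oxidation; the oxirane closes by 3-exo attack of the benzylic oxygen on the ring carbon), and this electron-poor diene is trapped in the same operation by the electron-rich cis-enediol derivative 3 in an inverse-electron-demand Diels–Alder reaction, a concerted asynchronous suprafacial [4+2] cycloaddition that forms both new C–C bonds and closes the bicyclo[2.2.2]octene. The closest known reaction type is the in situ trapping of spiro-epoxy and 6,6-dioxygenated cyclohexa-2,4-dienones by enol ethers and other alkenes, which is ortho- and endo-selective. Regiochemistry: the acyloxy-bearing carbon of 3 (β to the stronger silyloxy donor) is the nucleophilic terminus and should bond to the unsubstituted diene terminus remote from the carbonyl (largest LUMO coefficient), so the silyloxy carbon ends next to the methyl-bearing bridgehead. Stereochemistry: the Z geometry of 3 becomes the cis relation of the two oxygens, endo approach places both syn to the new etheno bridge (which sets the acyloxy carbon trans to the future side chain), and attack on the diene face syn to the oxirane oxygen (anti to its CH2) fixes the spiro centre relative to the adjacent bridgehead. The selectivity needed is cross-cycloaddition over dimerisation of 5, secured by the methyl group on the dienone α-carbon, which slows dimerisation, and by the excess of 3. The adduct is racemic; its absolute configuration is fixed in step 4.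

Step 4
Reactants: 6 racemic adduct
Product: 7 4-methyl-3-oxo-8-[(triethylsilyl)oxy]spiro[bicyclo[2.2.2]oct-5-ene-2,2′-oxiran]-7-yl 3-methylbutanoate as the single enantiomer shown by its SMILES
Conditions: (salen)CrN3 [CrN3 complex of N,N′-bis(3,5-di-tert-butylsalicylidene)cyclohexane-1,2-diamine; the antipode that consumes ent-6, fixed in a pilot run] (2 mol %), Me3SiN3 (0.55 equiv), tBuOMe, 0 °C
Reagents that add atoms: none
Why: Azidolytic kinetic resolution of a 2,2-disubstituted terminal epoxide by a chiral chromium–salen azide complex: ent-6 should be opened at the oxirane CH2 to a separable azido silyl ether while 7 keeps its oxirane, which fixes the absolute configuration of all stereocentres at once.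

Step 5
Reactants: 7 enantiopure keto-epoxide
Product: 8 3-hydroxy-4-methyl-8-[(triethylsilyl)oxy]spiro[bicyclo[2.2.2]oct-5-ene-2,2′-oxiran]-7-yl 3-methylbutanoate
Conditions: NaBH4, MeOH–CH2Cl2, −20 °C
Reagents that add atoms: none
Why: Borohydride reduction of the only ketone (an activated α,β-epoxy ketone) in the presence of the ester; the new carbinol is the later retro-aldol trigger and its configuration is irrelevant.

Step 6
Reactants: 8 epoxy alcohol
Product: 9 3-[(tert-butyldimethylsilyl)oxy]-4-methyl-8-[(triethylsilyl)oxy]spiro[bicyclo[2.2.2]oct-5-ene-2,2′-oxiran]-7-yl 3-methylbutanoate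
Conditions: tBuMe2SiOTf, 2,6-lutidine, CH2Cl2, −78 °C
Reagents that add atoms: tert-butyldimethylsilyl trifluoromethanesulfonate, CC(C)(C)[Si](C)(C)OS(=O)(=O)C(F)(F)F
Why: Silylation of the hindered secondary alcohol with a silyl triflate under buffered low-temperature conditions, which masks it during oxidation of the other carbinol.

Step 7
Reactants: 9 bis-silyl ether
Product: 10 3-[(tert-butyldimethylsilyl)oxy]-8-hydroxy-4-methylspiro[bicyclo[2.2.2]oct-5-ene-2,2′-oxiran]-7-yl 3-methylbutanoate
Conditions: HF·pyridine, pyridine, THF, 0 °C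
Reagents that add atoms: none
Why: Selective desilylation: the triethylsilyl ether is cleaved much faster than the tert-butyldimethylsilyl ether flanked by two fully substituted carbons, and buffered fluoride spares the epoxide and the ester.

Step 8
Reactants: 10 hydroxy ester
Product: 11 3-[(tert-butyldimethylsilyl)oxy]-4-methyl-8-oxospiro[bicyclo[2.2.2]oct-5-ene-2,2′-oxiran]-7-yl 3-methylbutanoate
Conditions: Dess–Martin periodinane, CH2Cl2, rt
Reagents that add atoms: none
Why: Dess–Martin oxidation of the only free alcohol gives the ketone next to the methyl-bearing bridgehead, i.e. a silyl-masked aldol set up for fragmentation.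

Step 9
Reactants: 11 β-silyloxy ketone
Product: 13 (1S,6R)-6-[(2R)-2-formyloxiran-2-yl]-3-methyl-2-oxocyclohex-3-en-1-yl 3-methylbutanoate, via desilylated ketol alkoxide 12 (not isolated)
Conditions: Bu4NF, THF, −20 to 0 °C; AcOH quench
Reagents that add atoms: none
Why: Fluoride frees the alkoxide, which should undergo a strain-driven retro-aldol fragmentation of the bridgehead–carbinol bond to give the aldehyde and a dienolate that equilibrates to the conjugated 2-methylcyclohexenone; the acyloxy carbon, the side-chain-bearing carbon and the oxirane carbon are not touched.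

Step 10
Reactants: 13 enone aldehyde
Product: 14 (1S,6R)-6-[(2R)-2-(1-hydroxybut-3-en-1-yl)oxiran-2-yl]-3-methyl-2-oxocyclohex-3-en-1-yl 3-methylbutanoate
Conditions: allyl bromide, In powder, THF–H2O, rt
Reagents that add atoms: allyl bromide, C=CCBr
Why: Barbier-type indium-mediated allylation is chemoselective for the aldehyde over the enone, ester and epoxide.

Step 11
Reactants: 14 enone
Product: 15 (1S,2S,6R)-2-hydroxy-6-[(2R)-2-(1-hydroxybut-3-en-1-yl)oxiran-2-yl]-3-methylcyclohex-3-en-1-yl 3-methylbutanoate (ring OH cis to the side chain, trans to the ester)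
Conditions: NaBH4, CeCl3·7H2O, MeOH, −78 °C
Reagents that add atoms: none
Why: Luche 1,2-reduction: hydride should add along the axial trajectory of the half-chair that has both ring substituents equatorial, giving the pseudo-equatorial allylic alcohol cis to the side chain and trans to the ester.

Step 12
Reactants: 15 allylic alcohol
Product: 16 2-hydroxy-4-[2-(1-hydroxybut-3-en-1-yl)oxiran-2-yl]-1-methyl-7-oxabicyclo[4.1.0]heptan-3-yl 3-methylbutanoate (ring oxirane and ring OH cis to the side chain)
Conditions: VO(acac)2 (cat.), tBuOOH, CH2Cl2, 0 °C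
Reagents that add atoms: tert-butyl hydroperoxide, CC(C)(C)OO
Why: Hydroxyl-directed vanadium-catalysed epoxidation delivers oxygen to the face of the cyclic allylic alcohol that bears the hydroxyl, i.e. cis to the side chain, and so sets both ring oxirane carbons; the monosubstituted homoallylic alkene reacts far more slowly.

Step 13
Reactants: 16 terminal alkene
Product: 17 2-hydroxy-4-[2-(1-hydroxy-4-methylpent-3-en-1-yl)oxiran-2-yl]-1-methyl-7-oxabicyclo[4.1.0]heptan-3-yl 3-methylbutanoate
Conditions: second-generation Grubbs catalyst (5 mol %), 2-methylbut-2-ene–CH2Cl2, 40 °C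
Reagents that add atoms: 2-methylbut-2-ene, CC=C(C)C
Why: Olefin cross-metathesis turns the allyl into a prenyl group with loss of propene; free alcohols, epoxides and the ester are tolerated.

Step 14
Reactants: 17 diol
Product: 18 (1S,3S,4R,6S)-1-methyl-4-[(2R)-2-(4-methylpent-3-enoyl)oxiran-2-yl]-2-oxo-7-oxabicyclo[4.1.0]heptan-3-yl 3-methylbutanoate
Conditions: Dess–Martin periodinane, NaHCO3, CH2Cl2, 0 °C to rt
Reagents that add atoms: none
Why: Buffered Dess–Martin oxidation of both secondary alcohols gives the ring epoxy ketone and the β,γ-unsaturated side-chain ketone without base, so the prenyl alkene should not move into conjugation.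

Step 15
Reactants: 18 prenyl ketone
Product: 19 (1S,3S,4R,6S)-4-{(2R)-2-[(2E)-4-hydroperoxy-4-methylpent-2-enoyl]oxiran-2-yl}-1-methyl-2-oxo-7-oxabicyclo[4.1.0]heptan-3-yl 3-methylbutanoate (target, CNP0131119.1)
Conditions: O2, tetraphenylporphyrin (cat.), visible light, CH2Cl2, −20 °C
Reagents that add atoms: dioxygen, O=O
Why: Schenck ene reaction of singlet oxygen with the trisubstituted alkene: abstraction of the hydrogen between carbonyl and alkene is favoured by the developing conjugation and should give the tertiary hydroperoxide with the E-enone, while epoxides, ketones and the ester are inert.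

**Compound list**

1 | allyl 3-methylbutanoate | CC(C)CC(=O)OCC=C | starting material
2 | 2-oxoethyl 3-methylbutanoate | CC(C)CC(=O)OCC=O | intermediate
3 | (Z)-2-[(triethylsilyl)oxy]ethenyl 3-methylbutanoate | CC(C)CC(=O)O/C=C\O[Si](CC)(CC)CC | intermediate
4 | 2-(hydroxymethyl)-6-methylphenol | Cc1cccc(CO)c1O | starting material
5 | 5-methyl-1-oxaspiro[2.5]octa-5,7-dien-4-one (racemic, not isolated) | CC1=CC=CC2(CO2)C1=O | intermediate
6 | racemic endo adduct, 4-methyl-3-oxo-8-[(triethylsilyl)oxy]spiro[bicyclo[2.2.2]oct-5-ene-2,2′-oxiran]-7-yl 3-methylbutanoate (SMILES shows the enantiomer carried on) | CC(C)CC(=O)O[C@@H]1[C@H](O[Si](CC)(CC)CC)[C@]2(C)C=C[C@H]1[C@@]1(CO1)C2=O | intermediate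
7 | the same adduct as single enantiomer | CC(C)CC(=O)O[C@@H]1[C@H](O[Si](CC)(CC)CC)[C@]2(C)C=C[C@H]1[C@@]1(CO1)C2=O | intermediate
8 | 3-hydroxy-4-methyl-8-[(triethylsilyl)oxy]spiro[bicyclo[2.2.2]oct-5-ene-2,2′-oxiran]-7-yl 3-methylbutanoate | CC(C)CC(=O)O[C@@H]1[C@H](O[Si](CC)(CC)CC)[C@]2(C)C=C[C@H]1[C@@]1(CO1)C2O | intermediate
9 | 3-[(tert-butyldimethylsilyl)oxy]-4-methyl-8-[(triethylsilyl)oxy]spiro[bicyclo[2.2.2]oct-5-ene-2,2′-oxiran]-7-yl 3-methylbutanoate | CC(C)CC(=O)O[C@@H]1[C@H](O[Si](CC)(CC)CC)[C@]2(C)C=C[C@H]1[C@@]1(CO1)C2O[Si](C)(C)C(C)(C)C | intermediate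
10 | 3-[(tert-butyldimethylsilyl)oxy]-8-hydroxy-4-methylspiro[bicyclo[2.2.2]oct-5-ene-2,2′-oxiran]-7-yl 3-methylbutanoate | CC(C)CC(=O)O[C@@H]1[C@H](O)[C@]2(C)C=C[C@H]1[C@@]1(CO1)C2O[Si](C)(C)C(C)(C)C | intermediate
11 | 3-[(tert-butyldimethylsilyl)oxy]-4-methyl-8-oxospiro[bicyclo[2.2.2]oct-5-ene-2,2′-oxiran]-7-yl 3-methylbutanoate | CC(C)CC(=O)O[C@@H]1C(=O)[C@]2(C)C=C[C@H]1[C@@]1(CO1)C2O[Si](C)(C)C(C)(C)C | intermediate
12 | 3-hydroxy-4-methyl-8-oxospiro[bicyclo[2.2.2]oct-5-ene-2,2′-oxiran]-7-yl 3-methylbutanoate (formed as its alkoxide, not isolated) | CC(C)CC(=O)O[C@@H]1C(=O)[C@]2(C)C=C[C@H]1[C@@]1(CO1)C2O | intermediate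
13 | (1S,6R)-6-[(2R)-2-formyloxiran-2-yl]-3-methyl-2-oxocyclohex-3-en-1-yl 3-methylbutanoate | CC(C)CC(=O)O[C@@H]1C(=O)C(C)=CC[C@H]1[C@]1(C=O)CO1 | intermediate
14 | (1S,6R)-6-[(2R)-2-(1-hydroxybut-3-en-1-yl)oxiran-2-yl]-3-methyl-2-oxocyclohex-3-en-1-yl 3-methylbutanoate | CC(C)CC(=O)O[C@@H]1C(=O)C(C)=CC[C@H]1[C@]1(C(O)CC=C)CO1 | intermediate
15 | (1S,2S,6R)-2-hydroxy-6-[(2R)-2-(1-hydroxybut-3-en-1-yl)oxiran-2-yl]-3-methylcyclohex-3-en-1-yl 3-methylbutanoate | CC(C)CC(=O)O[C@@H]1[C@@H](O)C(C)=CC[C@H]1[C@]1(C(O)CC=C)CO1 | intermediate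
16 | 2-hydroxy-4-[2-(1-hydroxybut-3-en-1-yl)oxiran-2-yl]-1-methyl-7-oxabicyclo[4.1.0]heptan-3-yl 3-methylbutanoate (ring oxirane and OH cis to the side chain) | CC(C)CC(=O)O[C@@H]1[C@@H](O)[C@@]2(C)O[C@H]2C[C@H]1[C@]1(C(O)CC=C)CO1 | intermediate
17 | 2-hydroxy-4-[2-(1-hydroxy-4-methylpent-3-en-1-yl)oxiran-2-yl]-1-methyl-7-oxabicyclo[4.1.0]heptan-3-yl 3-methylbutanoate | CC(C)CC(=O)O[C@@H]1[C@@H](O)[C@@]2(C)O[C@H]2C[C@H]1[C@]1(C(O)CC=C(C)C)CO1 | intermediate
18 | (1S,3S,4R,6S)-1-methyl-4-[(2R)-2-(4-methylpent-3-enoyl)oxiran-2-yl]-2-oxo-7-oxabicyclo[4.1.0]heptan-3-yl 3-methylbutanoate | CC(C)CC(=O)O[C@@H]1C(=O)[C@@]2(C)O[C@H]2C[C@H]1[C@]1(C(=O)CC=C(C)C)CO1 | intermediate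
19 | (1S,3S,4R,6S)-4-{(2R)-2-[(2E)-4-hydroperoxy-4-methylpent-2-enoyl]oxiran-2-yl}-1-methyl-2-oxo-7-oxabicyclo[4.1.0]heptan-3-yl 3-methylbutanoate | CC(C)CC(=O)O[C@@H]1C(=O)[C@@]2(C)O[C@H]2C[C@H]1[C@]1(C(=O)/C=C/C(C)(C)OO)CO1 | target

**Step count and risks**

Total step count: 15. Longest linear sequence: 15 steps (1 to 19; 13 steps from 4).

Steps most likely to fail:

Step 3. The dienone may dimerise faster than it is trapped, or the unsymmetrical alkene may add with the wrong orientation. The fallback sets out from 4 and comes back at 10. The two oxygens are brought in with symmetrical vinylene carbonate, which raises no regiochemical question and can serve as co-solvent. NaIO4 oxidation of 4 in its presence (or thermal cracking of the dienone dimer in it) should give the endo cyclic carbonate adduct F1, which is resolved as in step 4. NaBH4 then gives the carbinol F2, tBuMe2SiOTf its silyl ether F3, and K2CO3 in MeOH the cis-diol F4. Isovaleryl chloride with pyridine at −20 °C acylates the less hindered hydroxyl (next to the CH bridgehead) to give 10.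

Step 4. The catalyst may discriminate poorly between the enantiomers, or open this hindered keto-epoxide too slowly. The fallback sets out from 6 and comes back at 7: the racemate is separated by preparative chromatography on a polysaccharide chiral stationary phase, and no new compound is made.

Step 15. Singlet oxygen may abstract hydrogen from the geminal methyl groups instead of the CH2 between ketone and alkene, giving the secondary allylic hydroperoxide. The fallback sets out from 16 and comes back at 19. Dess–Martin oxidation of 16 gives the allyl diketone F5, which triethylamine isomerises to the (E)-propenyl ketone F6. 2-Methylbut-3-en-2-yl hydroperoxide F7 (from 2-methylbut-3-en-2-ol, H2O2 and H2SO4) is silylated with Et3SiCl and imidazole to its triethylsilyl peroxide F8. Cross-metathesis of F6 with F8 (second-generation Hoveyda–Grubbs catalyst) gives the silyl-protected hydroperoxide F9 with the E-enone, and HF·pyridine frees 19.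

Further compounds
F1 | step 3 | 4-methyl-3-oxospiro[bicyclo[2.2.2]oct-5-ene-2,2′-oxirane]-7,8-diyl carbonate (carbonate syn to C5=C6, oxirane oxygen syn to the C7–C8 bridge) | O=C3O[C@@H]1[C@H](O3)[C@]2(C)C=C[C@H]1[C@@]1(CO1)C2=O
F2 | step 3 | 3-hydroxy-4-methylspiro[bicyclo[2.2.2]oct-5-ene-2,2′-oxirane]-7,8-diyl carbonate | O=C3O[C@@H]1[C@H](O3)[C@]2(C)C=C[C@H]1[C@@]1(CO1)C2O
F3 | step 3 | 3-[(tert-butyldimethylsilyl)oxy]-4-methylspiro[bicyclo[2.2.2]oct-5-ene-2,2′-oxirane]-7,8-diyl carbonate | O=C3O[C@@H]1[C@H](O3)[C@]2(C)C=C[C@H]1[C@@]1(CO1)C2O[Si](C)(C)C(C)(C)C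
F4 | step 3 | 3-[(tert-butyldimethylsilyl)oxy]-4-methylspiro[bicyclo[2.2.2]oct-5-ene-2,2′-oxirane]-7,8-diol | O[C@@H]1[C@H](O)[C@]2(C)C=C[C@H]1[C@@]1(CO1)C2O[Si](C)(C)C(C)(C)C
F0 | step 4 | none | none
F5 | step 15 | (1S,3S,4R,6S)-4-[(2R)-2-(but-3-enoyl)oxiran-2-yl]-1-methyl-2-oxo-7-oxabicyclo[4.1.0]heptan-3-yl 3-methylbutanoate | CC(C)CC(=O)O[C@@H]1C(=O)[C@@]2(C)O[C@H]2C[C@H]1[C@]1(C(=O)CC=C)CO1
F6 | step 15 | (1S,3S,4R,6S)-4-{(2R)-2-[(2E)-but-2-enoyl]oxiran-2-yl}-1-methyl-2-oxo-7-oxabicyclo[4.1.0]heptan-3-yl 3-methylbutanoate | CC(C)CC(=O)O[C@@H]1C(=O)[C@@]2(C)O[C@H]2C[C@H]1[C@]1(C(=O)/C=C/C)CO1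
F7 | step 15 | 2-methylbut-3-en-2-yl hydroperoxide | C=CC(C)(C)OO
F8 | step 15 | triethyl[(2-methylbut-3-en-2-yl)peroxy]silane | C=CC(C)(C)OO[Si](CC)(CC)CC
F9 | step 15 | (1S,3S,4R,6S)-1-methyl-4-[(2R)-2-{(2E)-4-methyl-4-[(triethylsilyl)peroxy]pent-2-enoyl}oxiran-2-yl]-2-oxo-7-oxabicyclo[4.1.0]heptan-3-yl 3-methylbutanoate | CC(C)CC(=O)O[C@@H]1C(=O)[C@@]2(C)O[C@H]2C[C@H]1[C@]1(C(=O)/C=C/C(C)(C)OO[Si](CC)(CC)CC)CO1
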